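**Assumption:** the target has no stereocentre, so "single enantiomer" is read as the single (E)-C6''=C7'' isomer shown; mono-tert-butyl pimelate is taken as a purchasable starting material.

**Retrosynthetic overview**
- Last bond: N-acylation of the free aminomethyl-biphenol with (E)-8-methylnon-6-enoyl chloride, so the alkene enters after every hydrogenation.
- Biaryl C5'–C5''' bond: Suzuki–Miyaura coupling of two 5-bromovanillin-derived halves (a bromo 8-methylnonanamide and a formyl boronate); CHO becomes CH2NH2 by oxime hydrogenation with concurrent O-debenzylation.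
- Key C–C bond (C6–C7 of both C10 acyl chains): intermolecular Evans syn-aldol of a pimelate half-ester imide with isobutyraldehyde, then stereospecific anti dehydrative decarboxylation to the E-alkene; hydrogenating part of the acid gives the saturated chain.
- No ring is built: both arenes come from 5-bromovanillin, and the oxazolidinone is a recovered auxiliary.

**Route**

Step 1
Reactants: 1 7-(tert-butoxy)-7-oxoheptanoic acid (mono-tert-butyl pimelate); 2 (S)-4-benzyl-1,3-oxazolidin-2-one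
Product: 4 tert-butyl 7-[(4S)-4-benzyl-2-oxo-1,3-oxazolidin-3-yl]-7-oxoheptanoate, via mixed pivalic anhydride 3 (not isolated)
Conditions: PivCl, Et3N, THF, −20 °C; then LiCl, 2, −20 °C → rt
Reagents that add atoms: pivaloyl chloride, CC(C)(C)C(=O)Cl (pivaloyl group of 3 only; no atoms remain in 4)
Why: N-acylation of the oxazolidinone through the mixed anhydride occurs at the unhindered acyl carbonyl, and the tert-butyl ester is inert.

Step 2
Reactants: 4 tert-butyl 7-[(4S)-4-benzyl-2-oxo-1,3-oxazolidin-3-yl]-7-oxoheptanoate; 5 isobutyraldehyde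
Product: 8 tert-butyl (6S,7R)-6-{[(4S)-4-benzyl-2-oxo-1,3-oxazolidin-3-yl]carbonyl}-7-hydroxy-8-methylnonanoate, via Z-dibutylboron enolate 6 (not isolated), via dibutylboron aldolate 7 (not isolated)
Conditions: Bu2BOTf, iPr2NEt, CH2Cl2, 0 °C; 5, −78 → 0 °C; then pH 7 buffer, MeOH, 30% H2O2, 0 °C
Reagents that add atoms: dibutylboron triflate, CCCCB(CCCC)OS(=O)(=O)C(F)(F)F (Bu2B group of 6 and 7 only; no atoms remain in 8)
Why: Evans boron aldol addition, in which the Z(O)-enolate adds to the aldehyde through a closed Zimmerman–Traxler chair to give the syn aldol (6S,7R with the S auxiliary; only the syn relationship is needed later) and forms the C6–C7 bond.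

Step 3
Reactants: 8 tert-butyl (6S,7R)-6-{[(4S)-4-benzyl-2-oxo-1,3-oxazolidin-3-yl]carbonyl}-7-hydroxy-8-methylnonanoate
Product: 10 (2S,3R)-2-[5-(tert-butoxy)-5-oxopentyl]-3-hydroxy-4-methylpentanoic acid, via peroxy acid 9 (not isolated)
Conditions: LiOH·H2O, 30% H2O2, THF/H2O 3:1, 0 °C; aq. Na2SO3; extract 2; 1 M HCl to pH 3, 0 °C
Reagents that add atoms: hydrogen peroxide, OO (as LiOOH; both O in 9, one O kept in 10)
Why: Evans auxiliary cleavage, in which LiOOH attacks the exocyclic imide carbonyl selectively, the tert-butyl ester survives, sulfite reduces the peracid, and neither stereocentre epimerises at 0 °C.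

Step 4
Reactants: 10 (2S,3R)-2-[5-(tert-butoxy)-5-oxopentyl]-3-hydroxy-4-methylpentanoic acid
Product: 11 tert-butyl (E)-8-methylnon-6-enoate
Conditions: Me2NCH(OCH2tBu)2 (3 equiv), CHCl3, rt then 60 °C
Reagents that add atoms: none
Why: Dehydrative decarboxylation with a DMF acetal (Grob-type fragmentation) activates the β-hydroxyl as an O-formamidinium leaving group and expels CO2 anti-periplanar to it, so the syn acid gives the E-alkene stereospecifically while both stereocentres are erased.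

Step 5
Reactants: 11 tert-butyl (E)-8-methylnon-6-enoate
Product: 12 (E)-8-methylnon-6-enoic acid
Conditions: TFA/CH2Cl2 1:4, 0 °C → rt
Reagents that add atoms: none
Why: Acidolysis of the tert-butyl ester (E1 loss of isobutene) is clean and does not protonate the isolated 1,2-disubstituted alkene.

Step 6
Reactants: 12 (E)-8-methylnon-6-enoic acid (a portion)
Product: 13 8-methylnonanoic acid
Conditions: H2 (1 atm), 10% Pd/C, EtOAc, rt
Reagents that add atoms: none
Why: Catalytic hydrogenation of the isolated alkene is quantitative and touches nothing else.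

Step 7
Reactants: 14 5-bromovanillin
Product: 15 4-(benzyloxy)-3-bromo-5-methoxybenzaldehyde
Conditions: BnBr, K2CO3, DMF, 60 °C
Reagents that add atoms: benzyl bromide, BrCc1ccccc1
Why: Williamson etherification of the acidic phenol gives a benzyl ether that survives every step until the planned hydrogenolysis.

Step 8
Reactants: 15 4-(benzyloxy)-3-bromo-5-methoxybenzaldehyde
Product: 16 (E)-4-(benzyloxy)-3-bromo-5-methoxybenzaldehyde oxime
Conditions: NH2OH·HCl, NaOAc, EtOH/H2O, 70 °C
Reagents that add atoms: hydroxylamine hydrochloride, NO.Cl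
Why: Oxime condensation of an aryl aldehyde is essentially quantitative and gives the E-aldoxime.

Step 9
Reactants: 16 (E)-4-(benzyloxy)-3-bromo-5-methoxybenzaldehyde oxime
Product: 17 [4-(benzyloxy)-3-bromo-5-methoxyphenyl]methanamine
Conditions: Zn dust, AcOH, rt → 50 °C; aq. NH3 work-up
Reagents that add atoms: none
Why: Dissolving-metal (Zn/AcOH) reduction of the aldoxime gives the primary benzylamine without touching the aryl bromide or benzyl ether, which hydrogenation would cleave.

Step 10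
Reactants: 13 8-methylnonanoic acid; 17 [4-(benzyloxy)-3-bromo-5-methoxyphenyl]methanamine
Product: 19 N-[4-(benzyloxy)-3-bromo-5-methoxybenzyl]-8-methylnonanamide, via 8-methylnonanoyl chloride 18 (not isolated)
Conditions: (COCl)2, cat. DMF, CH2Cl2, 0 °C → rt, evaporate; then 17, Et3N, CH2Cl2, 0 °C → rt
Reagents that add atoms: oxalyl chloride, O=C(Cl)C(=O)Cl (Cl of 18 only; no atoms remain in 19)
Why: Acid chloride formation followed by N-acylation of the primary amine is the standard high-yielding capsaicinoid amide synthesis.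

Step 11
Reactants: 15 4-(benzyloxy)-3-bromo-5-methoxybenzaldehyde
Product: 20 4-(benzyloxy)-3-methoxy-5-(4,4,5,5-tetramethyl-1,3,2-dioxaborolan-2-yl)benzaldehyde
Conditions: B2pin2, PdCl2(dppf) (3 mol%), KOAc, 1,4-dioxane, 90 °C
Reagents that add atoms: bis(pinacolato)diboron, CC1(C)OB(OC1(C)C)B1OC(C)(C)C(C)(C)O1
Why: Miyaura borylation of the electron-poor aryl bromide tolerates the aldehyde and benzyl ether, and KOAc is too weak a base to cause Suzuki homocoupling.

Step 12
Reactants: 19 N-[4-(benzyloxy)-3-bromo-5-methoxybenzyl]-8-methylnonanamide; 20 4-(benzyloxy)-3-methoxy-5-(4,4,5,5-tetramethyl-1,3,2-dioxaborolan-2-yl)benzaldehyde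
Product: 21 N-{[2,2'-bis(benzyloxy)-5'-formyl-3,3'-dimethoxy-[1,1'-biphenyl]-5-yl]methyl}-8-methylnonanamide
Conditions: Pd(OAc)2 (3 mol%), SPhos (6 mol%), K3PO4, toluene/H2O 10:1, 90 °C
Reagents that add atoms: none
Why: Suzuki–Miyaura cross-coupling with the bulky electron-rich SPhos ligand copes with the ortho-alkoxy groups on both partners and gives the unsymmetrical biaryl without statistical mixtures.

Step 13
Reactants: 21 N-{[2,2'-bis(benzyloxy)-5'-formyl-3,3'-dimethoxy-[1,1'-biphenyl]-5-yl]methyl}-8-methylnonanamide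
Product: 22 N-({2,2'-bis(benzyloxy)-5'-[(E)-(hydroxyimino)methyl]-3,3'-dimethoxy-[1,1'-biphenyl]-5-yl}methyl)-8-methylnonanamide
Conditions: NH2OH·HCl, NaOAc, EtOH/THF, 60 °C
Reagents that add atoms: hydroxylamine hydrochloride, NO.Cl
Why: Oxime condensation is selective for the aldehyde, and the secondary amide and ethers are inert.

Step 14
Reactants: 22 N-({2,2'-bis(benzyloxy)-5'-[(E)-(hydroxyimino)methyl]-3,3'-dimethoxy-[1,1'-biphenyl]-5-yl}methyl)-8-methylnonanamide
Product: 23 N-{[5'-(aminomethyl)-2,2'-dihydroxy-3,3'-dimethoxy-[1,1'-biphenyl]-5-yl]methyl}-8-methylnonanamide hydrochloride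
Conditions: H2 (3 atm), 10% Pd/C, EtOH, HCl (1.5 equiv), rt
Reagents that add atoms: hydrogen chloride, Cl
Why: Catalytic hydrogenation in acidic ethanol reduces the aldoxime to the primary ammonium salt (acid suppresses secondary-amine formation) and hydrogenolyses both benzyl ethers in the same operation, before any alkene is present.

Step 15
Reactants: 23 N-{[5'-(aminomethyl)-2,2'-dihydroxy-3,3'-dimethoxy-[1,1'-biphenyl]-5-yl]methyl}-8-methylnonanamide hydrochloride; 12 (E)-8-methylnon-6-enoic acid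
Product: 25 6'',7''-dihydro-5',5'''-dicapsaicin, via (E)-8-methylnon-6-enoyl chloride 24 (not isolated)
Conditions: 12, (COCl)2, cat. DMF, CH2Cl2, 0 °C → rt, evaporate; then 23, NaHCO3, THF/H2O, 0 °C → rt
Reagents that add atoms: oxalyl chloride, O=C(Cl)C(=O)Cl (Cl of 24 only; no atoms remain in 25)
Why: Schotten–Baumann N-acylation under bicarbonate is chemoselective because the benzylic amine is far more nucleophilic than the hindered un-ionised phenols, and the E-alkene from step 4 is not exposed to reducing or isomerising conditions.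

**Compound list**
1 | 7-(tert-butoxy)-7-oxoheptanoic acid (mono-tert-butyl pimelate) | CC(C)(C)OC(=O)CCCCCC(=O)O | starting material
2 | (S)-4-benzyl-1,3-oxazolidin-2-one | O=C1N[C@@H](Cc2ccccc2)CO1 | starting material
3 | 7-(tert-butoxy)-7-oxoheptanoic pivalic anhydride | CC(C)(C)OC(=O)CCCCCC(=O)OC(=O)C(C)(C)C | intermediate
4 | tert-butyl 7-[(4S)-4-benzyl-2-oxo-1,3-oxazolidin-3-yl]-7-oxoheptanoate | CC(C)(C)OC(=O)CCCCCC(=O)N1[C@@H](Cc2ccccc2)COC1=O | intermediate
5 | isobutyraldehyde (2-methylpropanal) | CC(C)C=O | starting material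
6 | tert-butyl (Z)-7-[(4S)-4-benzyl-2-oxo-1,3-oxazolidin-3-yl]-7-[(dibutylboranyl)oxy]hept-6-enoate | CCCCB(CCCC)O/C(=C\CCCCC(=O)OC(C)(C)C)N1C(=O)OC[C@@H]1Cc1ccccc1 | intermediate
7 | tert-butyl (6S,7R)-6-{[(4S)-4-benzyl-2-oxo-1,3-oxazolidin-3-yl]carbonyl}-7-[(dibutylboranyl)oxy]-8-methylnonanoate | O=C1OC[C@H](Cc2ccccc2)N1C(=O)[C@@H](CCCCC(=O)OC(C)(C)C)[C@H](OB(CCCC)CCCC)C(C)C | intermediate
8 | tert-butyl (6S,7R)-6-{[(4S)-4-benzyl-2-oxo-1,3-oxazolidin-3-yl]carbonyl}-7-hydroxy-8-methylnonanoate | O=C1OC[C@H](Cc2ccccc2)N1C(=O)[C@@H](CCCCC(=O)OC(C)(C)C)[C@H](O)C(C)C | intermediate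
9 | (2S,3R)-2-[5-(tert-butoxy)-5-oxopentyl]-3-hydroxy-4-methylpentaneperoxoic acid | OOC(=O)[C@@H](CCCCC(=O)OC(C)(C)C)[C@H](O)C(C)C | intermediate
10 | (2S,3R)-2-[5-(tert-butoxy)-5-oxopentyl]-3-hydroxy-4-methylpentanoic acid | OC(=O)[C@@H](CCCCC(=O)OC(C)(C)C)[C@H](O)C(C)C | intermediate
11 | tert-butyl (E)-8-methylnon-6-enoate | CC(C)/C=C/CCCCC(=O)OC(C)(C)C | intermediate
12 | (E)-8-methylnon-6-enoic acid | CC(C)/C=C/CCCCC(=O)O | intermediate
13 | 8-methylnonanoic acid | CC(C)CCCCCCC(=O)O | intermediate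
14 | 5-bromovanillin (3-bromo-4-hydroxy-5-methoxybenzaldehyde) | COc1cc(C=O)cc(Br)c1O | starting material
15 | 4-(benzyloxy)-3-bromo-5-methoxybenzaldehyde | COc1cc(C=O)cc(Br)c1OCc1ccccc1 | intermediate
16 | (E)-4-(benzyloxy)-3-bromo-5-methoxybenzaldehyde oxime | COc1cc(/C=N/O)cc(Br)c1OCc1ccccc1 | intermediate
17 | [4-(benzyloxy)-3-bromo-5-methoxyphenyl]methanamine | COc1cc(CN)cc(Br)c1OCc1ccccc1 | intermediate
18 | 8-methylnonanoyl chloride | CC(C)CCCCCCC(=O)Cl | intermediate
19 | N-[4-(benzyloxy)-3-bromo-5-methoxybenzyl]-8-methylnonanamide | COc1cc(CNC(=O)CCCCCCC(C)C)cc(Br)c1OCc1ccccc1 | intermediate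
20 | 4-(benzyloxy)-3-methoxy-5-(4,4,5,5-tetramethyl-1,3,2-dioxaborolan-2-yl)benzaldehyde | COc1cc(C=O)cc(B2OC(C)(C)C(C)(C)O2)c1OCc1ccccc1 | intermediate
21 | N-{[2,2'-bis(benzyloxy)-5'-formyl-3,3'-dimethoxy-[1,1'-biphenyl]-5-yl]methyl}-8-methylnonanamide | COc1cc(C=O)cc(-c2cc(CNC(=O)CCCCCCC(C)C)cc(OC)c2OCc2ccccc2)c1OCc1ccccc1 | intermediate
22 | N-({2,2'-bis(benzyloxy)-5'-[(E)-(hydroxyimino)methyl]-3,3'-dimethoxy-[1,1'-biphenyl]-5-yl}methyl)-8-methylnonanamide | COc1cc(/C=N/O)cc(-c2cc(CNC(=O)CCCCCCC(C)C)cc(OC)c2OCc2ccccc2)c1OCc1ccccc1 | intermediate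
23 | N-{[5'-(aminomethyl)-2,2'-dihydroxy-3,3'-dimethoxy-[1,1'-biphenyl]-5-yl]methyl}-8-methylnonanamide hydrochloride | COc1cc(CN)cc(-c2cc(CNC(=O)CCCCCCC(C)C)cc(OC)c2O)c1O.Cl | intermediate
24 | (E)-8-methylnon-6-enoyl chloride | CC(C)/C=C/CCCCC(=O)Cl | intermediate
25 | 6'',7''-dihydro-5',5'''-dicapsaicin; (E)-N-({2,2'-dihydroxy-3,3'-dimethoxy-5'-[(8-methylnonanamido)methyl]-[1,1'-biphenyl]-5-yl}methyl)-8-methylnon-6-enamide | COc1cc(CNC(=O)CCCC/C=C/C(C)C)cc(-c2cc(CNC(=O)CCCCCCC(C)C)cc(OC)c2O)c1O | target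

**Count**
Total steps: 15. Longest linear sequence: 11 steps (1, 2, 3, 4, 5, 6, 10, 12, 13, 14, 15).

**Three steps most likely to fail, with fallbacks**

Step 4 (dehydrative decarboxylation). The risk is sluggish fragmentation at the purely aliphatic carbinol or some erosion of E purity. The fallback is a Julia–Kocienski olefination that sets out from isobutyraldehyde 5 and returns to the route at 11. Commercial tert-butyl 6-bromohexanoate is S-alkylated with 1-phenyl-1H-tetrazole-5-thiol (K2CO3, acetone) to tert-butyl 6-[(1-phenyl-1H-tetrazol-5-yl)sulfanyl]hexanoate F1. This is oxidised (30% H2O2, cat. ammonium molybdate, EtOH) to tert-butyl 6-[(1-phenyl-1H-tetrazol-5-yl)sulfonyl]hexanoate F2. Deprotonating F2 with KHMDS in DME at −60 °C and adding 5 gives 11 directly, with the high E selectivity typical of PT-sulfones and α-branched aldehydes.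

Step 12 (Suzuki coupling). The risk is protodeboronation of the formyl-aryl boronate 20 or slow coupling of two ortho-alkoxy partners. The fallback swaps the roles of the two halves so that boron sits on the electron-rich amide ring and the electron-poor bromo aldehyde is the electrophile; it sets out from 19 and returns at 21. Miyaura borylation of 19 (B2pin2, PdCl2(dppf), KOAc, dioxane, 90 °C) gives N-[4-(benzyloxy)-3-methoxy-5-(4,4,5,5-tetramethyl-1,3,2-dioxaborolan-2-yl)benzyl]-8-methylnonanamide F3. F3 is coupled with bromo aldehyde 15 (already in hand; Pd(OAc)2/SPhos, K3PO4, toluene/H2O) to give 21.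

Step 14 (oxime hydrogenation with debenzylation). The risk is secondary-amine formation through the imine or partial benzylic C–N hydrogenolysis. The fallback introduces nitrogen as an azide; it sets out from 21 and returns at 23. NaBH4 (MeOH/THF, 0 °C) reduces 21 to N-{[2,2'-bis(benzyloxy)-5'-(hydroxymethyl)-3,3'-dimethoxy-[1,1'-biphenyl]-5-yl]methyl}-8-methylnonanamide F4. Treatment with (PhO)2P(O)N3/DBU in toluene gives N-{[5'-(azidomethyl)-2,2'-bis(benzyloxy)-3,3'-dimethoxy-[1,1'-biphenyl]-5-yl]methyl}-8-methylnonanamide F5. Brief hydrogenation of F5 (H2, Pd/C, EtOH, 1.5 equiv HCl) reduces the azide cleanly and removes both benzyl groups to give 23.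

**Further compounds**
F1 | step 4 | tert-butyl 6-[(1-phenyl-1H-tetrazol-5-yl)sulfanyl]hexanoate | CC(C)(C)OC(=O)CCCCCSc1nnnn1-c1ccccc1
F2 | step 4 | tert-butyl 6-[(1-phenyl-1H-tetrazol-5-yl)sulfonyl]hexanoate | CC(C)(C)OC(=O)CCCCCS(=O)(=O)c1nnnn1-c1ccccc1
F3 | step 12 | N-[4-(benzyloxy)-3-methoxy-5-(4,4,5,5-tetramethyl-1,3,2-dioxaborolan-2-yl)benzyl]-8-methylnonanamide | COc1cc(CNC(=O)CCCCCCC(C)C)cc(B2OC(C)(C)C(C)(C)O2)c1OCc1ccccc1
F4 | step 14 | N-{[2,2'-bis(benzyloxy)-5'-(hydroxymethyl)-3,3'-dimethoxy-[1,1'-biphenyl]-5-yl]methyl}-8-methylnonanamide | COc1cc(CO)cc(-c2cc(CNC(=O)CCCCCCC(C)C)cc(OC)c2OCc2ccccc2)c1OCc1ccccc1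
F5 | step 14 | N-{[5'-(azidomethyl)-2,2'-bis(benzyloxy)-3,3'-dimethoxy-[1,1'-biphenyl]-5-yl]methyl}-8-methylnonanamide | COc1cc(CN=[N+]=[N-])cc(-c2cc(CNC(=O)CCCCCCC(C)C)cc(OC)c2OCc2ccccc2)c1OCc1ccccc1
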